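(The numbers in the tables were computed from invented constants; scatter was added.)

Target stayed far short of the substrate charged in the last readings of the earlier runs: oak read 46 % at 6.00 h and alder read 37 % at both 2.50 h and 6.00 h, while elm, with 3 equiv of coupling partner, read 60 %.

| flask | substrate | coupling partner | remark | time |
|---|---|---|---|---|
| cedar | 0.077 M | 1.5 equiv | run made earlier |  |
| oak | 0.11 M | 1.5 equiv | run made earlier |  |
| alder | 0.17 M | 1.5 equiv | run made earlier |  |
| elm | 0.077 M | 3 equiv | run made earlier |  |
| teal | 0.077 M | 1.50 equiv | one stirred flow tank at steady state, fed with the mixture as stated, mean residence time 5.0 h |  |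
| red | 0.077 M | 1.50 equiv (fed, over 4.00 h) | all but coupling partner at the start; coupling partner goes in evenly over 4.00 h, the run ends at 5.0 h | 5.0 h |
| amber | 0.077 M (fed, over 4.00 h) | 1.50 equiv | a stirred flask in which substrate is dosed at a steady rate over 4.00 h without added volume, worked up at 5.0 h | 5.0 h |
| violet | 0.077 M | 1.50 equiv | a closed flask charged with all of it at once and left for 5.0 h | 5.0 h |

| cedar: time / h | cedar: target / % | oak: time / h | oak: target / % | alder: time / h | alder: target / % | elm: time / h | elm: target / % |
|---|---|---|---|---|---|---|---|
| 0.833 | 13 | 0.833 | 17 | 0.500 | 15 | 0.500 | 14 |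
| 1.50 | 29 | 2.00 | 39 | 1.00 | 26 | 1.00 | 31 |
| 2.50 | 38 | 4.00 | 42 | 2.50 | 37 | 2.50 | 54 |
| 3.00 | 40 | 6.00 | 46 | 6.00 | 37 | 6.00 | 60 |

(each reading ± 1.5 percentage points)

- the stated concentrations are those of everything mixed, before any reaction; amounts are the same in each set-up
- the earlier runs were read with a standard deviation of 1.5 percentage points
- the feed brings no volume worth counting
- the earlier runs were made in a closed, stirred flask

- the set-up with the highest amount of target at the outlet or at the end, in percent of the substrate put in ("none" if the first two lie within 2 percentage points) (teal / red / amber / violet / none)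
- amount of target at the outlet or at the end, in percent of the substrate put in, teal
- amount of target at the outlet or at the end, in percent of the substrate put in, red
- amount of target at the outlet or at the end, in percent of the substrate put in, amber
- amount of target at the outlet or at the end, in percent of the substrate put in, violet

I built the flask up one process at a time. First I took the main step by itself, with target rising towards the whole charge. Cedar's 29 % at 1.50 h gave a rate constant of 0.228 h⁻¹, hence 68.0 % at 5.0 h. But that curve asked 49.5 % at 3.00 h, where cedar read 40 %.

So I added a competing loss, lumped as a stall level S, the target at which a run stops rising. I read S = 46.0 % from oak's last reading, with its scatter of 1.5 percentage points, because oak, at 0.11 M, stands closer to cedar's 0.077 M than alder's 0.17 M does. Cedar's reading then gave 0.664 h⁻¹ for the approach rate κ, the first-order rate constant, ln(S/(S−y))/t, with which target y closes its gap to S. This returned 39.7 % at 3.00 h for cedar, and 44.3 % for violet.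

Last came the vessels, keeping one S throughout. For teal, with mean residence time τ, the Damköhler number κτ is 3.32, so S·κτ/(1+κτ) gave 35.3 %. Averaging over portions dosed evenly for 4.00 h gave 37.7 % for both red and amber. I therefore ranked violet first.

The forecast differed, ranking red first with teal 31 %, red 45 %, amber 20 % and violet 42 %, on the view that “Partner is therefore being wasted”. The flasks gave teal 35.1 %, red 39.1 %, amber 42.2 % and violet 47.6 %, so violet came first.

    substrate + coupling partner ⇌ intermediate (K = 99.0 M⁻¹, k = 5.30 M⁻¹ h⁻¹)
    intermediate ⇌ target + by-product (K = 0.160 M, k = 1.60 h⁻¹)
    substrate + intermediate → side product (k = 9.20 M⁻¹ h⁻¹)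

Teal's 35.1 % stood against my 35.3 %, and violet's 47.6 % lay 3.3 points above my 44.3 %. With 1/κ at 1.51 h, my rule left violet 1.7 points still to gain after 5.0 h and then a flat line. Violet had not come to rest, though: left until 50.0 h, it held 44.3 % target, 3.3 points less than at 5.0 h.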